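**Remark on the structure.** The SMILES contains no stereocentre and no stereogenic double bond, so the target is achiral and no step has to control configuration; the side chain is read as an unbranched chain of 33 carbon atoms (tritriacontyl) on C2.

## Analysis of the target

Target 8 is 5-hydroxy-7-methoxy-2-tritriacontyl-4H-chromen-4-one (C43H74O4), a benzo-γ-pyrone (O1, C2, C3, C4, C4a, C5–C8, C8a) with a free OH on C5, a methyl ether on C7 and an unbranched alkyl chain C1′–C33′ on C2. There is no stereocentre, so the only relationship to secure is the regiochemistry of the A-ring: the 5-OH, chelated to the C4 carbonyl, versus the 7-OMe. The sensitive groups are the γ-pyrone, which opens at C2 with hydroxide or alkoxide, the C2=C3 bond, which is a Michael acceptor and can be hydrogenated, the electron-rich phloroglucinol-derived A-ring, and the vinylogously acidic C3–H and C1′–H2. The heterocycle is the easy part, because it is the cyclodehydration product of an aryl 1,3-diketone and the correctly oxygenated aryl methyl ketone 1 is an article of commerce. The hard part is the chain: 32 consecutive C(sp3)–C(sp3) bonds without any functional group, for which no C32–C34 chain reagent is a practical commercial material and whose long-chain precursors are waxes that dissolve poorly at the low temperatures of enolate chemistry. The feature the route exploits is the C16′–C17′ bond in the middle of the chain, which joins two methylene carbons with no functional group nearby. C2 and C1′–C16′ together are the 17 carbons left of a C18 diacid after its distal carboxyl is removed, and C17′–C33′ are the 17 alkyl carbons of stearic acid. A decarboxylative radical coupling at this bond joins two carbons of like polarity and leaves no functional group behind, which is what a bare polymethylene chain asks for.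

## Retrosynthetic reasoning

**Disconnection 1 (key step).** The C16′–C17′ bond of 8 is cut homolytically, giving chromone acid 6 and stearic acid 7, each carrying a carboxyl group on the carbon that becomes a chain methylene. A polar coupling here would leave an alkene, alkyne or ketone to be removed next to a reducible pyranone. An anodic crossed Kolbe coupling gives the saturated chain directly. Cutting at the midpoint means both halves come from commercial C18 acids, and every intermediate before the last step is an ordinary, soluble compound. The forward step must discharge both carboxylates at platinum without oxidising the A-ring, and must favour the cross-product over the two symmetrical ones. Exchanging 7 for another fatty acid would give the chain homologues of this chromone family from the same acid 6.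

**Disconnection 2.** The O1–C2 bond of 6 is cut, and the carboxyl group is traced back to its tert-butyl ester. This leads to aryl 1,3-diketone 4 via the diketo acid 5. The two phenolic OH groups of 4 are equivalent, so ring closure can give only one chromone, and the OH that does not close becomes the chelated 5-OH. One acidic operation should cleave the ester and close the ring.

**Disconnection 3.** The C2–C3 bond of the future pyranone (C18–C19 of the icosanoate chain of 4) is cut. This is a Claisen-type C-acylation of the methyl ketone 1, as its polyanion, with acid chloride 3, made in the flask from the commercial half-ester 2. The 5-OH/7-OMe pattern is bought with 1 and never has to be differentiated.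

## Alternatives that were turned down

Alternative 1: The textbook route. Disconnection: O1–C2 and C2–C3 of the pyranone, with the complete chain in the acyl partner. Forward key step: C-acylation of the polyanion of 1 with tetratriacontanoyl chloride A1 (a Claisen/Baker–Venkataraman reaction) to give the diketone 1-(2,6-dihydroxy-4-methoxyphenyl)hexatriacontane-1,3-dione A2 , then acid cyclodehydration of A2 to 8. Turned down for three reasons:
- The key step forms the easiest bond of the molecule and leaves the real problem inside the reagent. A1 is not a practical commercial material and would itself have to be assembled in several chain-extension steps.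
- A1 and A2 are waxes that should be nearly insoluble in ethereal solvents at the temperatures a polyanion acylation needs, so the one polar C–C bond formation would run heterogeneously.
- Every homologue would need its own long acyl chloride of the A1 type.

Alternative 2: The biomimetic polyketide route. Disconnection: C4a–C5 of the benzene ring and O1–C2, copying the type III polyketide synthase assembly from a fatty acyl starter and four malonate units. Forward key step: Claisen cyclisation, mediated by a magnesium alkoxide, of the open-chain ester methyl 3,5,7,9-tetraoxodotetracontanoate A3 , with C6 attacking the C1 ester. In-flask cyclodehydration would then give the dihydroxychromone 5,7-dihydroxy-2-tritriacontyl-4H-chromen-4-one A4 , and selective 7-O-methylation of A4 would give 8. Turned down for four reasons: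
- It builds from acyclic material two rings whose aromatic half, correctly methylated, is bought in 1.
- A3 still needs the C34 acyl unit plus several polyanion steps.
- Nothing in A3 forces the Claisen mode over the aldol modes, which would lead to resorcylate-type and pyrone products.
- The 7-OH of A4 needs a separate methylation at the end, and this step has to spare the 5-OH of A4 .

Alternative 3: Chain attachment by enolate alkylation. Disconnection: C1′–C2′. Forward key step: double deprotonation of 5-hydroxy-7-methoxy-2-methyl-4H-chromen-4-one (eugenin) A5 with two equivalents of a lithium amide, then alkylation of the vinylogous enolate of A5 at the 2-methyl group with 1-bromodotriacontane A6 to give 8 directly. Turned down for three reasons: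
- A6 is not commercial and would take several steps to make from shorter alcohols.
- An SN2 reaction of the waxy primary bromide A6 is slow at the low temperature at which the dianion of A5 is stable. The competing pathways are then C3-alkylation, a second alkylation at the still acidic C1′, and opening of the pyranone.
- As in Alternative 1, the key step leaves thirty-one of the chain bonds to a reagent that does not exist on the shelf.

Key step: step 3

## Route

Step 1
Reactants: 1 1-(2,6-dihydroxy-4-methoxyphenyl)ethan-1-one (2′,6′-dihydroxy-4′-methoxyacetophenone); 2 18-(tert-butoxy)-18-oxooctadecanoic acid (octadecanedioic acid mono-tert-butyl ester)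
Product: 4 tert-butyl 20-(2,6-dihydroxy-4-methoxyphenyl)-18,20-dioxoicosanoate, via tert-butyl 18-chloro-18-oxooctadecanoate 3 (not isolated)
Conditions: (a) 2, 1-chloro-N,N,2-trimethylprop-1-en-1-amine (1.0 equiv), CH2Cl2, 0 °C to rt; (b) 1 (2.0 equiv), LiHMDS (6.0 equiv), THF, −78 to −20 °C; then solution of 3, −78 °C to rt; cold 1 M HCl
Reagents that add atoms: none
Why: Claisen-type C-acylation of the lithium polyanion of an o-hydroxyacetophenone with an acid chloride (the one-pot variant of the Baker–Venkataraman synthesis); the neutral α-chloroenamine makes 3 without acid, so the tert-butyl ester survives. The second equivalent of the trianion of 1 serves as the base for the diketone formed, so the enolisable acid chloride meets no free amide base, and any O-acylated phenoxide should converge on 4 by enolate-driven O-to-C acyl transfer on warming.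

Step 2
Reactants: 4 tert-butyl 20-(2,6-dihydroxy-4-methoxyphenyl)-18,20-dioxoicosanoate
Product: 6 17-(5-hydroxy-7-methoxy-4-oxo-4H-chromen-2-yl)heptadecanoic acid, via 20-(2,6-dihydroxy-4-methoxyphenyl)-18,20-dioxoicosanoic acid 5 (not isolated)
Conditions: TFA–CH2Cl2 (1:1), rt; evaporate; then cat. H2SO4, AcOH, 90 °C
Reagents that add atoms: none
Why: Acidolysis of the tert-butyl ester (alkyl–oxygen cleavage, isobutene leaves) followed by acid-catalysed cyclodehydration of the o-hydroxyaryl 1,3-diketone (6-exo-trig addition of a phenol OH to the C18 ketone, then loss of water from the hemiketal). The two OH groups are equivalent, so only one chromone can form, and the remaining OH becomes the chelated 5-OH. Both free ring positions are flanked by two oxygen substituents, which should disfavour tert-butylation, and acetic acid as solvent cannot esterify the new carboxylic acid.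

Step 3
Reactants: 6 17-(5-hydroxy-7-methoxy-4-oxo-4H-chromen-2-yl)heptadecanoic acid; 7 octadecanoic acid (stearic acid, ca. 6 equiv)
Product: 8 5-hydroxy-7-methoxy-2-tritriacontyl-4H-chromen-4-one
Conditions: smooth Pt anode, Pt cathode, undivided cell, KOH (ca. 5 mol% of total acid), MeOH–pyridine (5:1), 50 °C, constant current ca. 0.25 A cm−2, ca. 1.3 F per mol of total acid, stopped while still weakly acidic
Reagents that add atoms: none
Why: Crossed Kolbe electrolysis: above the critical potential both carboxylates are discharged at the platinum anode to acyloxy radicals that lose CO2 in the adsorbed layer, and the two primary radicals, 16-(chromen-2-yl)hexadecyl from 6 and heptadecyl from 7, combine to form the C16′–C17′ bond of 8 while protons are reduced to H2 at the cathode. The closest known reaction type is the mixed Kolbe coupling of an ω-functionalised alkanoic acid (classically a diacid half-ester) with a fatty acid, the standard electrochemical entry to very long chains; no ring is closed and no stereocentre is formed. Cross- versus homo-coupling is statistical, so the cheap acid 7 is used in about six-fold excess to channel most radicals derived from 6 into the cross-product; the two symmetrical homo-coupling products (a hydrocarbon and a bis-chromone) differ so much in polarity from 8 that hot filtration and chromatography should separate them. The one-electron pathway is secured by the substrate: both radicals are primary and unstabilised, with no α-heteroatom or α-aryl group, so further oxidation to carbocations (Hofer–Moest pathway) should be minor at high current density on smooth platinum in weakly acidic methanol. Chemoselectivity against the arene rests on three features of 6: the carboxylate that anchors the molecule in the anode layer is sixteen methylenes away from the chromone, the A-ring is deactivated by the C4 carbonyl, and the 5-OH is chelated and stays un-ionised in the largely unneutralised medium; the dense carboxylate layer at Kolbe potentials is what normally shields more easily oxidised neutral species such as the solvent. Radical addition to C2=C3 should not compete, because C2 is fully substituted and radical–radical coupling in the concentrated anode layer is much faster. The cathode should not reduce the chromone, because proton discharge on platinum occurs at a far less negative potential.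

## Compound list

1 | 1-(2,6-dihydroxy-4-methoxyphenyl)ethan-1-one | CC(=O)c1c(O)cc(OC)cc1O | starting material
2 | 18-(tert-butoxy)-18-oxooctadecanoic acid | OC(=O)CCCCCCCCCCCCCCCCC(=O)OC(C)(C)C | starting material
3 | tert-butyl 18-chloro-18-oxooctadecanoate | ClC(=O)CCCCCCCCCCCCCCCCC(=O)OC(C)(C)C | intermediate
4 | tert-butyl 20-(2,6-dihydroxy-4-methoxyphenyl)-18,20-dioxoicosanoate | COc1cc(O)c(C(=O)CC(=O)CCCCCCCCCCCCCCCCC(=O)OC(C)(C)C)c(O)c1 | intermediate
5 | 20-(2,6-dihydroxy-4-methoxyphenyl)-18,20-dioxoicosanoic acid | COc1cc(O)c(C(=O)CC(=O)CCCCCCCCCCCCCCCCC(=O)O)c(O)c1 | intermediate
6 | 17-(5-hydroxy-7-methoxy-4-oxo-4H-chromen-2-yl)heptadecanoic acid | OC(=O)CCCCCCCCCCCCCCCCc1cc(=O)c2c(O)cc(OC)cc2o1 | intermediate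
7 | octadecanoic acid (stearic acid) | CCCCCCCCCCCCCCCCCC(=O)O | starting material
8 | 5-hydroxy-7-methoxy-2-tritriacontyl-4H-chromen-4-one | CCCCCCCCCCCCCCCCCCCCCCCCCCCCCCCCCc1cc(=O)c2c(O)cc(OC)cc2o1 | target

## Step count and risk

Total step count: 3. Longest linear sequence: 3 steps (1 → 4 → 6 → 8).

**Step 3 (key step).** Most likely to go wrong:
- competing anodic oxidation of the electron-rich A-ring, with film formation on the platinum;
- addition of alkyl radicals to the C2=C3 bond;
- blocking of the anode by the waxy coupling products, which lowers the current density and shifts the reaction towards two-electron products.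

All three arise because the substrate meets an oxidising electrode. The fallback therefore moves the decarboxylative coupling to the cathode. It sets out from 6 and 7. Each acid is esterified with N-hydroxyphthalimide (DIC, cat. DMAP, CH2Cl2; the chelated 5-OH should not be acylated) to give 1,3-dioxoisoindolin-2-yl 17-(5-hydroxy-7-methoxy-4-oxo-4H-chromen-2-yl)heptadecanoate F1 and 1,3-dioxoisoindolin-2-yl octadecanoate F2. A nickel-catalysed electroreductive doubly decarboxylative C(sp3)–C(sp3) coupling of F1 with about three equivalents of F2 should then form the same C16′–C17′ bond (NiCl2·6H2O, a terpyridine-type ligand, AgNO3, sacrificial Mg anode, carbon cathode, NMP, rt; dilute HCl work-up). The fallback comes back to the route at 8.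

**Step 1.** Most likely to go wrong:
- ketene formation from the enolisable acid chloride;
- O-acylation of a phenoxide that does not rearrange;
- a second acylation at the new diketone.

All stem from running an intermolecular C-acylation on a polyanion. The fallback makes the C–C bond intramolecularly by the classical two-operation Baker–Venkataraman sequence. It sets out from 1 and 2. Steglich esterification (DCC, cat. DMAP, CH2Cl2, slight excess of 1) should give the mono-aryl ester 1-(2-acetyl-3-hydroxy-5-methoxyphenyl) 18-tert-butyl octadecanedioate F3. Treatment of F3 with KOtBu (3 equiv) in THF (0 °C to rt, then dilute HCl) should then transfer the acyl group from oxygen to the enolate carbon. The fallback comes back to the route at 4.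

**Step 2.** Most likely to go wrong:
- capture of the tert-butyl cation by the electron-rich ring during acidolysis;
- incomplete dehydration of the cyclic hemiketal.

The fallback replaces alkyl–oxygen cleavage by acyl–oxygen hydrolysis, so that no carbocation is generated. It sets out from 1. Commercial 18-methoxy-18-oxooctadecanoic acid F4 is converted with oxalyl chloride (cat. DMF, CH2Cl2) into methyl 18-chloro-18-oxooctadecanoate F5. F5 should acylate the trianion of 1 under the conditions of step 1 to give methyl 20-(2,6-dihydroxy-4-methoxyphenyl)-18,20-dioxoicosanoate F6. Heating F6 in 6 M aqueous HCl–AcOH at reflux should close the pyranone and hydrolyse the methyl ester in the same flask. The fallback comes back to the route at 6.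

## Further compounds

F1 | step 3 | 1,3-dioxoisoindolin-2-yl 17-(5-hydroxy-7-methoxy-4-oxo-4H-chromen-2-yl)heptadecanoate | O=C(CCCCCCCCCCCCCCCCc1cc(=O)c2c(O)cc(OC)cc2o1)ON1C(=O)c2ccccc2C1=O
F2 | step 3 | 1,3-dioxoisoindolin-2-yl octadecanoate | CCCCCCCCCCCCCCCCCC(=O)ON1C(=O)c2ccccc2C1=O
F3 | step 1 | 1-(2-acetyl-3-hydroxy-5-methoxyphenyl) 18-tert-butyl octadecanedioate | CC(=O)c1c(O)cc(OC)cc1OC(=O)CCCCCCCCCCCCCCCCC(=O)OC(C)(C)C
F4 | step 2 | 18-methoxy-18-oxooctadecanoic acid | COC(=O)CCCCCCCCCCCCCCCCC(=O)O
F5 | step 2 | methyl 18-chloro-18-oxooctadecanoate | COC(=O)CCCCCCCCCCCCCCCCC(=O)Cl
F6 | step 2 | methyl 20-(2,6-dihydroxy-4-methoxyphenyl)-18,20-dioxoicosanoate | COC(=O)CCCCCCCCCCCCCCCCC(=O)CC(=O)c1c(O)cc(OC)cc1O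
A1 | alternative 1 | tetratriacontanoyl chloride | CCCCCCCCCCCCCCCCCCCCCCCCCCCCCCCCCC(=O)Cl
A2 | alternative 1 | 1-(2,6-dihydroxy-4-methoxyphenyl)hexatriacontane-1,3-dione | CCCCCCCCCCCCCCCCCCCCCCCCCCCCCCCCCC(=O)CC(=O)c1c(O)cc(OC)cc1O
A3 | alternative 2 | methyl 3,5,7,9-tetraoxodotetracontanoate | CCCCCCCCCCCCCCCCCCCCCCCCCCCCCCCCCC(=O)CC(=O)CC(=O)CC(=O)CC(=O)OC
A4 | alternative 2 | 5,7-dihydroxy-2-tritriacontyl-4H-chromen-4-one | CCCCCCCCCCCCCCCCCCCCCCCCCCCCCCCCCc1cc(=O)c2c(O)cc(O)cc2o1
A5 | alternative 3 | 5-hydroxy-7-methoxy-2-methyl-4H-chromen-4-one (eugenin) | Cc1cc(=O)c2c(O)cc(OC)cc2o1
A6 | alternative 3 | 1-bromodotriacontane | CCCCCCCCCCCCCCCCCCCCCCCCCCCCCCCCBr
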